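(The readings are simulated with constants of no real substance; noise was put on by code.)

Start from the amounts: the flask asked about holds 25 mM of substrate against 27.5 mM of first nucleophile and 30.0 mM of second nucleophile, and the south run is this same flask followed so far.

all flasks: first nucleophile 27.5 mM
- south: substrate 25 mM; second nucleophile 30 mM; the very flask that is asked about, followed so far
- south-east: substrate 17 mM; second nucleophile 30 mM; run made earlier
- flask: substrate 25 mM; second nucleophile 30.0 mM; time 50 h

| run | time / h | other capture product / % | target / % |
|---|---|---|---|
| south | 2.00 | 17.2 | 1.4 |
| south | 5.00 | 37.0 | 2.1 |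
| south | 10.0 | 60.6 | 2.1 |
| south | 15.0 | 72.5 | 2.9 |
| south-east | 4.00 | 32.4 | 2.2 |
| south-east | 12.0 | 67.1 | 2.0 |
| south-east | 25.0 | 85.7 | 2.3 |
| south-east | 40.0 | 89.6 | 1.1 |

(standard deviation of a reading: 0.5 percentage points)

- ratio of other capture product to target at 30 min
- ratio of other capture product to target at 5.0 h
- ratio of other capture product to target at 50 h

Run it slowly, treating the two products as rivals and taking each capture to cost one second nucleophile. For the first instants, replace the falling [second nucleophile] by its mean. At 2.00 h the south reading of 17.2 % has spent 4.30 mM, so the mean is 27.8 mM, while target has taken 0.350 mM of first nucleophile, so hold that at 27.5 mM. The reading ratio then gives 12.1 for the selectivity factor S, the other capture product formed per target formed at equal [second nucleophile] and [first nucleophile]. It is rough, with a scatter of 0.5 percentage points on 1.4 %. At 30 min the charges give me a ratio of 13.2.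

In the middle, the mean [second nucleophile] to 5.0 h is 25.4 mM, which gives 11.2, but the reading stands higher at 17.6. Read the gap as target formed that no longer stands, and commit to the reading.

For the end, take other capture product near the south-east 40.0 h reading of 89.6 %. This flask then keeps 7.60 mM of second nucleophile and south-east 14.8 mM, less here, so late product here splits 3.35 to one, against 6.51 to one there. Commit to a ratio at 50 h in this flask below the south-east reading of 81.5, itself rough, with 1.1 % of target against a scatter of 0.5 points.

The forecast gives 12, 16.5 and 140, the last above that south-east reading and, in its words, “very uncertain”. The flask gives 14.3, 16.7 and 58.0.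

    substrate → intermediate (k = 0.110 h⁻¹)
    first nucleophile + intermediate → target (k = 14.0 M⁻¹ h⁻¹)
    second nucleophile + intermediate → other capture product (k = 180 M⁻¹ h⁻¹)
    first nucleophile + target → over-reaction product (k = 0.390 M⁻¹ h⁻¹)
    target ⇌ isomer of the product (K = 5.60, k = 0.140 h⁻¹)

Fed with the amounts at 50 h, second nucleophile at 26.1 % and first nucleophile at 89.1 % of their charges, S gives a split of newly formed product of 3.88 to one in this flask. At the charged concentrations, intermediate has a half-life of 0.13 h by capture against 1.8 h by the making of target.

For the neighbour flask with 120 mM of second nucleophile, S gives 52.9 at 30 min; that flask gives 57.8.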